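**Monomethyl lithospermate by bromine-guided oxidative cross-coupling of a caffeate with a rosmarinate**

## The problem

The target is a 2,3-trans-2-aryl-2,3-dihydrobenzofuran-3-carboxylate whose benzo ring carries four contiguous substituents: O1 at C7a, C3 at C3a, an (E)-propenoate at C4 and a hydroxyl at C7. The propenoate is esterified with (R)-3-(3,4-dihydroxyphenyl)lactic acid. Of the three stereocentres, C2 and C3 control each other: the trans arrangement is the stable one and C3 is epimerisable. The lactate centre lies too far from the ring to direct anything, and can only make the two trans antipodes diastereomeric and hence separable. The molecule holds a methyl ester next to a free acid and an α-acyloxy ester, so the acid must be carried in differentiated form from the start and no saponification is allowed. The E-cinnamate rules out hydrogenolysis, the two catechols and the C7 phenol are sensitive to air and base, and the C2–O1 bond, para to a hydroxyl, can open to a quinone methide. The enabling feature is that C2 and C3, with their aryl and CO2Me groups, are the two alkene carbons of a caffeate, while O1, C7a and C3a are a phenol oxygen and its ortho carbon in the caffeoyl ring of a rosmarinate. The difficulty is that this ortho carbon lies between the hydroxyl and the side chain; a phenoxyl radical would sooner react at the free para carbon (the later C5).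

## Retrosynthesis

**16 from 14.** The last cut removes four aryl benzyl ethers and one tert-butyl ester. Benzyl is chosen because it survives Ag2O and can be removed without hydrogen, by BCl3 with pentamethylbenzene. The tert-butyl ester falls in the same Lewis-acid operation on warming, through pentahydroxy ester 15, while the methyl ester stays. The forward step must spare the cinnamate, the methyl ester and the C2–O1 bond.

**14 from 13.** The C5–H bond is traced back to C5–Br. The bromine is a blocking atom that occupies the carbon para to the coupling phenol during the key step. Bromine is preferred to tert-butyl, whose removal needs strong acid, and to silyl, which would be lost by ipso substitution during the coupling. The forward step is a hydrodebromination that must leave a cinnamate, a free phenol and four benzyl ethers alone.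

**13 from 9 and 11 (key disconnection).** The cuts are C3–C3a and O1–C2. This removes the dihydrofuran ring, both ring stereocentres and the only hindered C–C bond in one step. It leaves methyl 3-O-benzylcaffeate 11 and bromo-rosmarinate 9, which already holds the E-alkene, the R centre and all oxygens. Cutting C2–C3 or the arene bonds instead would need the side chain to be attached later. The free hydroxyls are placed to steer the oxidation. In 11 the para hydroxyl is free so that a para-quinone methide can form. In 9 only the hydroxyl meta to the side chain is free, so that its oxygen becomes O1; the neighbouring oxygen is benzylated so that no ortho-quinone can form. The forward reaction must achieve cross- instead of homo-coupling, C–C instead of C–O bonding, and attack at the hindered ortho carbon. It passes through quinone methide phenol 12. No facial control is available, so the step is expected to give both trans diastereomers, to be separated.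

**9 from 3 and 7.** The cinnamate C=C is cut by a Knoevenagel–Doebner condensation of aldehyde 3 with malonic half-ester 7, via arylidene intermediate 8. This is preferred to esterifying a cinnamic acid with the hindered alcohol 6, which would need protection of the free phenol. It is also preferred to a Heck reaction, for which the ring bromine would be the wrong halide.

**7 from 6, 5 and 4.** The malonyl group comes from Meldrum's acid and alcohol 6 without base. Alcohol 6 comes from (R)-danshensu 4 by tert-butyl esterification (5) and benzylation of the catechol. The R centre is bought, not made.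

**3 from 2 and 1.** The bromine cannot be put in by brominating 4-(benzyloxy)-3-hydroxybenzaldehyde, because phenols of the isovanillin type brominate between hydroxyl and formyl, at the carbon that must stay free. The bromine is therefore bought in place as 6-bromopiperonal 1. The acetal is cleaved to catechol 2, and the hydroxyl para to the formyl group, the more acidic one, is benzylated to give 3.

**11 from 10.** A Wittig reaction of 3-(benzyloxy)-4-hydroxybenzaldehyde 10 gives the caffeate in one step.

## Roads not taken

**Alternative 1:** Diels–Alder benzannulation on a preformed lactone.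
- **Cut:** the benzo ring is cut at C5–C6 and C7–C7a, so the carbocycle is built last on a chiral five-membered ring.
- **Forward key step:** the vinylketene silyl acetal A1 (a 5-silyloxy-2,3-dihydrofuran with a 3,3-dimethoxyprop-1-en-2-yl group at C4) adds but-3-yn-2-one. The CH2 terminus bonds to the alkyne CH, and the silyloxy-bearing ketene acetal carbon (the later C7a) bonds to the acetyl-bearing alkyne carbon. Loss of silanol then gives arene A2.
- **Merits:** both ring stereocentres are set on a butyrolactone, where trans is the stable arrangement and asymmetric entries exist. No material is lost to a statistical face choice, and in this respect the road is better than the chosen plan. The regiochemistry follows from the polarity of diene and ynone.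
- **Weak points:** A2 is far from the target. The acetyl group must become a hydroxyl by Baeyer–Villiger oxidation and acetate cleavage next to a methyl ester. The dimethoxymethyl group must become an aldehyde and then the side chain, so five or more steps follow the key step. In the lactone that leads to A1, C3–H is α to the ester and β to the ring oxygen, so enolisation competes with epimerisation and with E1cB ring opening. In the adduct, C7a carries two leaving groups, and loss of the ring oxygen instead of silanol would open the dihydrofuran.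
- **Comparison:** the chosen plan is shorter and more convergent, since one step gives skeleton, oxygenation and side chain. Against the stereocontrol of Alternative 1 it can only set a diastereomer separation that discards up to half of the coupled material.

**Alternative 2:** oxidative ring contraction of a flavanone.
- **Cut:** C3–C3a is cut as a 1,2-shift of ring A, so the dihydrofuran comes from a chromanone.
- **Forward key step:** the (2S)-5-bromoflavanone A3, treated with PhI(OAc)2 and H2SO4 in HC(OMe)3, is converted to ester A4. Ring A migrates from the ketal carbon to C3 and the old carbonyl carbon becomes CO2Me. A Heck reaction at C4–Br would then add the side chain.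
- **Merits:** the reaction type is known for flavanones. C2 is untouched and the trans ester follows from the mechanism. The absolute configuration comes from the flavanone, not from a separation. On precedent this road is better than the chosen key step.
- **Weak points:** enantioenriched A3 is configurationally labile, because acid opens it to the chalcone, the more so with an electron-rich aryl group at C2. The ring that must migrate is deactivated by bromine, while the dibenzyloxyphenyl group is the better migrating group and would lead to an isoflavone. Benzyl ethers must survive H2SO4. The 6-bromo-2-hydroxyacetophenone needed for A3 is not readily available. The side chain costs a further step.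
- **Comparison:** the length is similar, but the chosen plan needs no strong acid and installs the chain before the coupling. Because the ring contraction itself is sound on a ring A without bromine, it is kept as the fallback for the key step, in a bromine-free form.

**Alternative 3:** gold-catalysed furan–ynol ether cascade.
- **Cut:** C3a–C7a and C6–C7 are cut; the benzo ring comes from a furan and an ethynyl ether.
- **Forward key step:** Ph3PAuNTf2 activates the ethynyl ether of A5. Furan C2 attacks the oxygen-bearing alkyne carbon, the opened furan recloses through an arene oxide, and the furan oxygen becomes the C7 hydroxyl of A6.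
- **Merits:** the position of the C7 hydroxyl is fixed by the mechanism, so no blocking atom and no debromination are needed. In this respect the road is better than the chosen plan. The conditions are catalytic and neutral, and both stereocentres are set beforehand.
- **Weak points:** A5 is an alkyl ethynyl ether with a β-hydrogen that is also α to an ester. Thermal loss of ketene and base-induced β-elimination both lead to a cinnamate. Putting the ethynyl group on a hindered benzylic alcohol beside an enolisable ester is itself hard. The relative configuration of A5 needs a selective aldol-type reaction of a furylacetate. A6 still needs silyl ether cleavage, oxidation and chain extension.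
- **Comparison:** the sequence is longer and runs through fragile intermediates. The chosen plan sets convergence and robust precursors against it, and pays for its regiochemistry with one bromine and one extra step.

Key step: step 8

Assumption: (R)-danshensu 4 is used as the free acid, liberated from its commercial sodium salt by acidification; 6-bromopiperonal 1 and 3-(benzyloxy)-4-hydroxybenzaldehyde 10 are taken as purchasable.

## Route

Step 1
Reactants: 1 6-bromopiperonal (6-bromo-1,3-benzodioxole-5-carbaldehyde)
Product: 2 2-bromo-4,5-dihydroxybenzaldehyde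
Conditions: BBr3, CH2Cl2, −78 °C to rt; then H2O
Reagents that add atoms: none
Why: Lewis-acid cleavage of the methylenedioxy acetal, a standard route from piperonals to catechols; the aryl bromide and the aldehyde are inert and no stereocentre is involved.

Step 2
Reactants: 2 2-bromo-4,5-dihydroxybenzaldehyde
Product: 3 4-(benzyloxy)-2-bromo-5-hydroxybenzaldehyde
Conditions: BnBr (1.05 equiv), NaHCO3, DMF, 40 °C
Reagents that add atoms: benzyl bromide, BrCc1ccccc1
Why: Williamson etherification; the hydroxyl para to the formyl group is the more acidic, so hydrogen carbonate forms only its phenoxide and monobenzylation takes place there, as with 3,4-dihydroxybenzaldehyde.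

Step 3
Reactants: 4 (R)-danshensu, (2R)-3-(3,4-dihydroxyphenyl)-2-hydroxypropanoic acid
Product: 5 tert-butyl (2R)-3-(3,4-dihydroxyphenyl)-2-hydroxypropanoate
Conditions: Cl3CC(=NH)Ot-Bu, THF–cyclohexane, rt
Reagents that add atoms: tert-butyl 2,2,2-trichloroacetimidate, CC(C)(C)OC(=N)C(Cl)(Cl)Cl
Why: Esterification with a trichloroacetimidate; the carboxylic acid protonates the imidate and is tert-butylated without added catalyst, whereas phenols and the secondary alcohol need a Lewis acid, and the R centre is not touched.

Step 4
Reactants: 5 tert-butyl (2R)-3-(3,4-dihydroxyphenyl)-2-hydroxypropanoate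
Product: 6 tert-butyl (2R)-3-[3,4-bis(benzyloxy)phenyl]-2-hydroxypropanoate
Conditions: BnBr (2.2 equiv), K2CO3, acetone, reflux
Reagents that add atoms: benzyl bromide, BrCc1ccccc1
Why: Williamson etherification of the catechol; carbonate does not deprotonate the aliphatic hydroxyl and does not enolise the α-hydroxy ester, so the alcohol stays free and the R centre intact.

Step 5
Reactants: 6 tert-butyl (2R)-3-[3,4-bis(benzyloxy)phenyl]-2-hydroxypropanoate
Product: 7 3-{[(2R)-3-[3,4-bis(benzyloxy)phenyl]-1-(tert-butoxy)-1-oxopropan-2-yl]oxy}-3-oxopropanoic acid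
Conditions: Meldrum's acid, toluene, 105 °C
Reagents that add atoms: Meldrum's acid (2,2-dimethyl-1,3-dioxane-4,6-dione), CC1(C)OC(=O)CC(=O)O1
Why: Thermal alcoholysis of Meldrum's acid acylates the alcohol with loss of acetone and gives the malonic half-ester directly, the established entry to rosmarinate esters; no base is present, so the R centre is preserved.

Step 6
Reactants: 3 4-(benzyloxy)-2-bromo-5-hydroxybenzaldehyde; 7 3-{[(2R)-3-[3,4-bis(benzyloxy)phenyl]-1-(tert-butoxy)-1-oxopropan-2-yl]oxy}-3-oxopropanoic acid
Product: 9 tert-butyl (2R)-3-[3,4-bis(benzyloxy)phenyl]-2-{[(2E)-3-[4-(benzyloxy)-2-bromo-5-hydroxyphenyl]prop-2-enoyl]oxy}propanoate, via arylidenemalonic half-ester 8 (not isolated)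
Conditions: pyridine, piperidine (cat.), 50 °C
Reagents that add atoms: none
Why: Knoevenagel–Doebner condensation; the half-ester condenses with the aldehyde and the arylidene intermediate 8 loses CO2 to give the E-cinnamate. The free phenol is tolerated and the lactate centre is a spectator under the weakly basic conditions.

Step 7
Reactants: 10 3-(benzyloxy)-4-hydroxybenzaldehyde
Product: 11 methyl (2E)-3-[3-(benzyloxy)-4-hydroxyphenyl]prop-2-enoate
Conditions: Ph3P=CHCO2Me, toluene, 90 °C
Reagents that add atoms: methyl (triphenylphosphoranylidene)acetate, COC(=O)C=P(c1ccccc1)(c1ccccc1)c1ccccc1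
Why: Wittig olefination with a stabilised ylide gives the E-cinnamate and tolerates the free para-hydroxyl, as in the preparation of ferulate esters from vanillin.

Step 8
Reactants: 9 tert-butyl (2R)-3-[3,4-bis(benzyloxy)phenyl]-2-{[(2E)-3-[4-(benzyloxy)-2-bromo-5-hydroxyphenyl]prop-2-enoyl]oxy}propanoate; 11 methyl (2E)-3-[3-(benzyloxy)-4-hydroxyphenyl]prop-2-enoate
Product: 13 methyl (2S,3S)-7-(benzyloxy)-2-[3-(benzyloxy)-4-hydroxyphenyl]-4-[(1E)-3-{[(2R)-3-[3,4-bis(benzyloxy)phenyl]-1-(tert-butoxy)-1-oxopropan-2-yl]oxy}-3-oxoprop-1-en-1-yl]-5-bromo-2,3-dihydro-1-benzofuran-3-carboxylate, via quinone methide phenol 12 (not isolated)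
Conditions: Ag2O (1.5 equiv), 4 Å MS, PhH–acetone (2:1), rt, dark, 11 (2 equiv) added slowly by syringe pump; then chromatography and preparative HPLC of the two trans diastereomers
Reagents that add atoms: none
Why: Proposed new method: Ag2O oxidises both phenols by one electron; the radical of 11 carries spin at the ester-bearing alkene carbon and the radical of 9 at the ring carbons ortho and para to its oxygen, and since the para carbon holds bromine and one ortho carbon the benzyloxy group, only bonding at the CH between hydroxyl and side chain can be followed by rearomatisation, which forms C3–C3a and gives quinone methide phenol 12. The closest known reaction type is the Ag2O dehydrodimerisation of ferulate and caffeate esters to trans-dihydrobenzofuran neolignans, here extended to a cross-coupling at the other ortho carbon with the help of the bromine blocking device known from para–ortho phenol couplings. The dihydrofuran closes by 5-exo-trig addition of the phenol oxygen to the exocyclic carbon of the para-quinone methide (O1–C2), which restores the second arene. C3 is set in the radical coupling, where the remote lactate centre gives no useful facial bias, so both C3 configurations are expected; C2 is set in the ring closure under control of C3, the aryl group adding anti to CO2Me to give the trans ring, which is also the more stable isomer. Cross- over homo-coupling relies on the persistent radical effect: the blocked and hindered radical of 9 has no productive self-coupling and accumulates, while the transient radical of 11 is kept dilute by slow addition. C–C over C–O coupling is favoured by the dry, non-nucleophilic medium, in which an O-linked quinone methide finds no nucleophile. The (2S,3S) product 13 and its (2R,3R) counterpart are diastereomers through the R lactate centre and should separate on preparative HPLC; the configuration of each isomer would be established by carrying it through to the final product and comparing that with the natural compound.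

Step 9
Reactants: 13 methyl (2S,3S)-7-(benzyloxy)-2-[3-(benzyloxy)-4-hydroxyphenyl]-4-[(1E)-3-{[(2R)-3-[3,4-bis(benzyloxy)phenyl]-1-(tert-butoxy)-1-oxopropan-2-yl]oxy}-3-oxoprop-1-en-1-yl]-5-bromo-2,3-dihydro-1-benzofuran-3-carboxylate
Product: 14 methyl (2S,3S)-7-(benzyloxy)-2-[3-(benzyloxy)-4-hydroxyphenyl]-4-[(1E)-3-{[(2R)-3-[3,4-bis(benzyloxy)phenyl]-1-(tert-butoxy)-1-oxopropan-2-yl]oxy}-3-oxoprop-1-en-1-yl]-2,3-dihydro-1-benzofuran-3-carboxylate
Conditions: Pd(PPh3)4 (cat.), HCO2Na, DMF, 80 °C
Reagents that add atoms: none
Why: Palladium-catalysed hydrodehalogenation; zerovalent palladium inserts into the C5–Br bond, formate exchanges for bromide and delivers hydride with loss of CO2, and reductive elimination gives the C5–H bond. The nearly neutral formate medium spares the esters, the benzyl ethers and the C2–O1 bond, and the phosphine-ligated catalyst does not reduce the cinnamate.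

Step 10
Reactants: 14 methyl (2S,3S)-7-(benzyloxy)-2-[3-(benzyloxy)-4-hydroxyphenyl]-4-[(1E)-3-{[(2R)-3-[3,4-bis(benzyloxy)phenyl]-1-(tert-butoxy)-1-oxopropan-2-yl]oxy}-3-oxoprop-1-en-1-yl]-2,3-dihydro-1-benzofuran-3-carboxylate
Product: 16 monomethyl lithospermate, (2R)-3-(3,4-dihydroxyphenyl)-2-{[(2E)-3-[(2S,3S)-2-(3,4-dihydroxyphenyl)-7-hydroxy-3-(methoxycarbonyl)-2,3-dihydro-1-benzofuran-4-yl]prop-2-enoyl]oxy}propanoic acid, via pentahydroxy tert-butyl ester 15 (not isolated)
Conditions: BCl3 (excess), C6HMe5, CH2Cl2, −78 °C, then 0 °C; aqueous MeOH work-up; reversed-phase HPLC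
Reagents that add atoms: none
Why: Lewis-acid debenzylation with pentamethylbenzene as a non-basic cation scavenger cleaves the four aryl benzyl ethers at −78 °C (15), and the tert-butyl ester is cleaved on warming. The reagent is neither hydrolytic nor reducing, so the methyl ester, the E-alkene and the three stereocentres are left as they are.

## Compound list

1 | 6-bromopiperonal (6-bromo-1,3-benzodioxole-5-carbaldehyde) | O=Cc1cc2OCOc2cc1Br | starting material
2 | 2-bromo-4,5-dihydroxybenzaldehyde | O=Cc1cc(O)c(O)cc1Br | intermediate
3 | 4-(benzyloxy)-2-bromo-5-hydroxybenzaldehyde | O=Cc1cc(O)c(OCc2ccccc2)cc1Br | intermediate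
4 | (R)-danshensu, (2R)-3-(3,4-dihydroxyphenyl)-2-hydroxypropanoic acid | O[C@H](Cc1ccc(O)c(O)c1)C(=O)O | starting material
5 | tert-butyl (2R)-3-(3,4-dihydroxyphenyl)-2-hydroxypropanoate | O[C@H](Cc1ccc(O)c(O)c1)C(=O)OC(C)(C)C | intermediate
6 | tert-butyl (2R)-3-[3,4-bis(benzyloxy)phenyl]-2-hydroxypropanoate | O[C@H](Cc1ccc(OCc2ccccc2)c(OCc2ccccc2)c1)C(=O)OC(C)(C)C | intermediate
7 | 3-{[(2R)-3-[3,4-bis(benzyloxy)phenyl]-1-(tert-butoxy)-1-oxopropan-2-yl]oxy}-3-oxopropanoic acid | OC(=O)CC(=O)O[C@H](Cc1ccc(OCc2ccccc2)c(OCc2ccccc2)c1)C(=O)OC(C)(C)C | intermediate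
8 | arylidenemalonic half-ester: 3-[4-(benzyloxy)-2-bromo-5-hydroxyphenyl]-2-({[(2R)-3-[3,4-bis(benzyloxy)phenyl]-1-(tert-butoxy)-1-oxopropan-2-yl]oxy}carbonyl)prop-2-enoic acid (alkene geometry not defined) | OC(=O)C(=Cc1cc(O)c(OCc2ccccc2)cc1Br)C(=O)O[C@H](Cc1ccc(OCc2ccccc2)c(OCc2ccccc2)c1)C(=O)OC(C)(C)C | intermediate
9 | tert-butyl (2R)-3-[3,4-bis(benzyloxy)phenyl]-2-{[(2E)-3-[4-(benzyloxy)-2-bromo-5-hydroxyphenyl]prop-2-enoyl]oxy}propanoate | O=C(/C=C/c1cc(O)c(OCc2ccccc2)cc1Br)O[C@H](Cc1ccc(OCc2ccccc2)c(OCc2ccccc2)c1)C(=O)OC(C)(C)C | intermediate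
10 | 3-(benzyloxy)-4-hydroxybenzaldehyde | O=Cc1ccc(O)c(OCc2ccccc2)c1 | starting material
11 | methyl (2E)-3-[3-(benzyloxy)-4-hydroxyphenyl]prop-2-enoate | COC(=O)/C=C/c1ccc(O)c(OCc2ccccc2)c1 | intermediate
12 | quinone methide phenol: tert-butyl (2R)-3-[3,4-bis(benzyloxy)phenyl]-2-{[(2E)-3-{4-(benzyloxy)-6-bromo-3-hydroxy-2-[(2R)-3-[3-(benzyloxy)-4-oxocyclohexa-2,5-dien-1-ylidene]-1-methoxy-1-oxopropan-2-yl]phenyl}prop-2-enoyl]oxy}propanoate (geometry of the exocyclic alkene not defined) | COC(=O)[C@H](C=C1C=CC(=O)C(OCc2ccccc2)=C1)c1c(O)c(OCc2ccccc2)cc(Br)c1/C=C/C(=O)O[C@H](Cc1ccc(OCc2ccccc2)c(OCc2ccccc2)c1)C(=O)OC(C)(C)C | intermediate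
13 | methyl (2S,3S)-7-(benzyloxy)-2-[3-(benzyloxy)-4-hydroxyphenyl]-4-[(1E)-3-{[(2R)-3-[3,4-bis(benzyloxy)phenyl]-1-(tert-butoxy)-1-oxopropan-2-yl]oxy}-3-oxoprop-1-en-1-yl]-5-bromo-2,3-dihydro-1-benzofuran-3-carboxylate | COC(=O)[C@H]1c2c(/C=C/C(=O)O[C@H](Cc3ccc(OCc4ccccc4)c(OCc4ccccc4)c3)C(=O)OC(C)(C)C)c(Br)cc(OCc3ccccc3)c2O[C@@H]1c1ccc(O)c(OCc2ccccc2)c1 | intermediate
14 | methyl (2S,3S)-7-(benzyloxy)-2-[3-(benzyloxy)-4-hydroxyphenyl]-4-[(1E)-3-{[(2R)-3-[3,4-bis(benzyloxy)phenyl]-1-(tert-butoxy)-1-oxopropan-2-yl]oxy}-3-oxoprop-1-en-1-yl]-2,3-dihydro-1-benzofuran-3-carboxylate | COC(=O)[C@H]1c2c(/C=C/C(=O)O[C@H](Cc3ccc(OCc4ccccc4)c(OCc4ccccc4)c3)C(=O)OC(C)(C)C)ccc(OCc3ccccc3)c2O[C@@H]1c1ccc(O)c(OCc2ccccc2)c1 | intermediate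
15 | methyl (2S,3S)-4-[(1E)-3-{[(2R)-1-(tert-butoxy)-3-(3,4-dihydroxyphenyl)-1-oxopropan-2-yl]oxy}-3-oxoprop-1-en-1-yl]-2-(3,4-dihydroxyphenyl)-7-hydroxy-2,3-dihydro-1-benzofuran-3-carboxylate | COC(=O)[C@H]1c2c(/C=C/C(=O)O[C@H](Cc3ccc(O)c(O)c3)C(=O)OC(C)(C)C)ccc(O)c2O[C@@H]1c1ccc(O)c(O)c1 | intermediate
16 | monomethyl lithospermate, (2R)-3-(3,4-dihydroxyphenyl)-2-{[(2E)-3-[(2S,3S)-2-(3,4-dihydroxyphenyl)-7-hydroxy-3-(methoxycarbonyl)-2,3-dihydro-1-benzofuran-4-yl]prop-2-enoyl]oxy}propanoic acid | COC(=O)[C@H]1c2c(/C=C/C(=O)O[C@H](Cc3ccc(O)c(O)c3)C(=O)O)ccc(O)c2O[C@@H]1c1ccc(O)c(O)c1 | target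

## Step count and risks

Total: 10 steps. Longest linear sequence: 7 steps (4 → 5 → 6 → 7 → 9 → 13 → 14 → 16; steps 3, 4, 5, 6, 8, 9, 10).

**Step 8 (key step, proposed new method).** The most likely failure is that homo-dimerisation of 11 through its own free ortho carbon outruns the cross-coupling, because the carbon of 9 that must react is flanked by the hydroxyl-bearing carbon and the side chain. Coupling through oxygen and further oxidation of the free phenol of the product are the next concerns. Even when the coupling works, the missing facial control means that up to half of the coupled material is the unwanted trans diastereomer.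

The fallback uses known chemistry only. It sets out from 6 and comes back to the route at 16. It builds the dihydrofuran by flavanone ring contraction and attaches the side chain by carboxylate-directed C–H olefination.
- Commercial 2',3'-dihydroxyacetophenone is benzylated at the non-chelated hydroxyl (BnBr, K2CO3) to 1-[3-(benzyloxy)-2-hydroxyphenyl]ethan-1-one F1.
- Claisen–Schmidt condensation with commercial 3,4-bis(benzyloxy)benzaldehyde (KOH, EtOH) gives the chalcone (2E)-1-[3-(benzyloxy)-2-hydroxyphenyl]-3-[3,4-bis(benzyloxy)phenyl]prop-2-en-1-one F2.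
- Oxa-Michael ring closure (NaOAc, EtOH, reflux) and chromatography on a chiral phase give (2S)-8-(benzyloxy)-2-[3,4-bis(benzyloxy)phenyl]-2,3-dihydro-4H-chromen-4-one F3.
- Ring contraction with PhI(OAc)2 and H2SO4 in HC(OMe)3 leaves C2 untouched and gives the trans ester methyl (2S,3S)-7-(benzyloxy)-2-[3,4-bis(benzyloxy)phenyl]-2,3-dihydro-1-benzofuran-3-carboxylate F4.
- LiOH gives (2S,3S)-7-(benzyloxy)-2-[3,4-bis(benzyloxy)phenyl]-2,3-dihydro-1-benzofuran-3-carboxylic acid F5.
- Alcohol 6 is acylated with acryloyl chloride and Et3N to tert-butyl (2R)-2-(acryloyloxy)-3-[3,4-bis(benzyloxy)phenyl]propanoate F6.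
- Pd(OAc)2 with N-acetylisoleucine, KHCO3 and O2 in tert-amyl alcohol joins F5 and F6 at C4, ortho to the carboxyl-bearing carbon, a reaction type established for α-aryl acetic acids. The product is (2S,3S)-7-(benzyloxy)-2-[3,4-bis(benzyloxy)phenyl]-4-[(1E)-3-{[(2R)-3-[3,4-bis(benzyloxy)phenyl]-1-(tert-butoxy)-1-oxopropan-2-yl]oxy}-3-oxoprop-1-en-1-yl]-2,3-dihydro-1-benzofuran-3-carboxylic acid F7.
- Me3SiCHN2 in MeOH–toluene gives the methyl ester, methyl (2S,3S)-7-(benzyloxy)-2-[3,4-bis(benzyloxy)phenyl]-4-[(1E)-3-{[(2R)-3-[3,4-bis(benzyloxy)phenyl]-1-(tert-butoxy)-1-oxopropan-2-yl]oxy}-3-oxoprop-1-en-1-yl]-2,3-dihydro-1-benzofuran-3-carboxylate F8.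
- BCl3 with C6HMe5, as in step 10, then gives 16.

**Step 9.** The risk is conjugate reduction of the cinnamate by a palladium hydride. A second risk is erosion of the ring configuration, if the free para-hydroxyl opens the C2–O1 bond to a quinone methide in warm DMF. The fallback avoids metal hydrides and bases altogether: radical-chain hydrodebromination of 13 with (Me3Si)3SiH and AIBN in toluene at 80 °C, where the aryl radical takes a hydrogen atom from the silane. It sets out from 13 and comes back at 14 without a new compound.

**Step 10.** The risks are incomplete cleavage of the tert-butyl ester at the temperature the product tolerates, ionisation of the C2–O1 bond under Lewis acid at 0 °C, and C-benzylation of the electron-rich catechols if the scavenger is outrun. The fallback separates the two deprotections so that each runs under its mildest conditions. It sets out from 14 and comes back at 16. Trifluoroacetic acid in CH2Cl2 at 0 °C first cleaves the tert-butyl ester to (2R)-3-[3,4-bis(benzyloxy)phenyl]-2-{[(2E)-3-[(2S,3S)-7-(benzyloxy)-2-[3-(benzyloxy)-4-hydroxyphenyl]-3-(methoxycarbonyl)-2,3-dihydro-1-benzofuran-4-yl]prop-2-enoyl]oxy}propanoic acid F9. BCl3 with C6HMe5 is then used at −78 °C only.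

**Step 6 (with step 5).** The risks are partial epimerisation of the α-acyloxy ester centre in warm pyridine–piperidine, plain decarboxylation of 7 to the acetate before it condenses with the hindered ortho-bromo aldehyde, and loss of the tert-butyl ester from the malonic acid at 105 °C in step 5. The fallback replaces the malonate by a phosphonate. It sets out from 6 and comes back at 9. Alcohol 6 is esterified with diethylphosphonoacetic acid (EDC, DMAP) to tert-butyl (2R)-3-[3,4-bis(benzyloxy)phenyl]-2-{[2-(diethoxyphosphoryl)acetyl]oxy}propanoate F10. A Horner–Wadsworth–Emmons reaction with 3 under LiCl and i-Pr2NEt in MeCN at rt, with an extra equivalent of base for the phenol, gives the E-alkene of 9.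

## Further compounds

F1 | step 8 | 1-[3-(benzyloxy)-2-hydroxyphenyl]ethan-1-one | CC(=O)c1cccc(OCc2ccccc2)c1O
F2 | step 8 | (2E)-1-[3-(benzyloxy)-2-hydroxyphenyl]-3-[3,4-bis(benzyloxy)phenyl]prop-2-en-1-one | O=C(/C=C/c1ccc(OCc2ccccc2)c(OCc2ccccc2)c1)c1cccc(OCc2ccccc2)c1O
F3 | step 8 | (2S)-8-(benzyloxy)-2-[3,4-bis(benzyloxy)phenyl]-2,3-dihydro-4H-chromen-4-one | O=C1C[C@@H](c2ccc(OCc3ccccc3)c(OCc3ccccc3)c2)Oc2c(OCc3ccccc3)cccc12
F4 | step 8 | methyl (2S,3S)-7-(benzyloxy)-2-[3,4-bis(benzyloxy)phenyl]-2,3-dihydro-1-benzofuran-3-carboxylate | COC(=O)[C@H]1c2cccc(OCc3ccccc3)c2O[C@@H]1c1ccc(OCc2ccccc2)c(OCc2ccccc2)c1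
F5 | step 8 | (2S,3S)-7-(benzyloxy)-2-[3,4-bis(benzyloxy)phenyl]-2,3-dihydro-1-benzofuran-3-carboxylic acid | OC(=O)[C@H]1c2cccc(OCc3ccccc3)c2O[C@@H]1c1ccc(OCc2ccccc2)c(OCc2ccccc2)c1
F6 | step 8 | tert-butyl (2R)-2-(acryloyloxy)-3-[3,4-bis(benzyloxy)phenyl]propanoate | C=CC(=O)O[C@H](Cc1ccc(OCc2ccccc2)c(OCc2ccccc2)c1)C(=O)OC(C)(C)C
F7 | step 8 | (2S,3S)-7-(benzyloxy)-2-[3,4-bis(benzyloxy)phenyl]-4-[(1E)-3-{[(2R)-3-[3,4-bis(benzyloxy)phenyl]-1-(tert-butoxy)-1-oxopropan-2-yl]oxy}-3-oxoprop-1-en-1-yl]-2,3-dihydro-1-benzofuran-3-carboxylic acid | OC(=O)[C@H]1c2c(/C=C/C(=O)O[C@H](Cc3ccc(OCc4ccccc4)c(OCc4ccccc4)c3)C(=O)OC(C)(C)C)ccc(OCc3ccccc3)c2O[C@@H]1c1ccc(OCc2ccccc2)c(OCc2ccccc2)c1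
F8 | step 8 | methyl (2S,3S)-7-(benzyloxy)-2-[3,4-bis(benzyloxy)phenyl]-4-[(1E)-3-{[(2R)-3-[3,4-bis(benzyloxy)phenyl]-1-(tert-butoxy)-1-oxopropan-2-yl]oxy}-3-oxoprop-1-en-1-yl]-2,3-dihydro-1-benzofuran-3-carboxylate | COC(=O)[C@H]1c2c(/C=C/C(=O)O[C@H](Cc3ccc(OCc4ccccc4)c(OCc4ccccc4)c3)C(=O)OC(C)(C)C)ccc(OCc3ccccc3)c2O[C@@H]1c1ccc(OCc2ccccc2)c(OCc2ccccc2)c1
F0 | step 9 | none | none
F9 | step 10 | (2R)-3-[3,4-bis(benzyloxy)phenyl]-2-{[(2E)-3-[(2S,3S)-7-(benzyloxy)-2-[3-(benzyloxy)-4-hydroxyphenyl]-3-(methoxycarbonyl)-2,3-dihydro-1-benzofuran-4-yl]prop-2-enoyl]oxy}propanoic acid | COC(=O)[C@H]1c2c(/C=C/C(=O)O[C@H](Cc3ccc(OCc4ccccc4)c(OCc4ccccc4)c3)C(=O)O)ccc(OCc3ccccc3)c2O[C@@H]1c1ccc(O)c(OCc2ccccc2)c1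
F10 | step 6 | tert-butyl (2R)-3-[3,4-bis(benzyloxy)phenyl]-2-{[2-(diethoxyphosphoryl)acetyl]oxy}propanoate | CCOP(=O)(OCC)CC(=O)O[C@H](Cc1ccc(OCc2ccccc2)c(OCc2ccccc2)c1)C(=O)OC(C)(C)C
A1 | alternative 1 | methyl (2S,3S)-2-[3,4-bis(benzyloxy)phenyl]-5-[(tert-butyldimethylsilyl)oxy]-4-(3,3-dimethoxyprop-1-en-2-yl)-2,3-dihydrofuran-3-carboxylate | COC(=O)[C@H]1C(C(=C)C(OC)OC)=C(O[Si](C)(C)C(C)(C)C)O[C@@H]1c1ccc(OCc2ccccc2)c(OCc2ccccc2)c1
A2 | alternative 1 | methyl (2S,3S)-7-acetyl-2-[3,4-bis(benzyloxy)phenyl]-4-(dimethoxymethyl)-2,3-dihydro-1-benzofuran-3-carboxylate | COC(=O)[C@H]1c2c(C(OC)OC)ccc(C(C)=O)c2O[C@@H]1c1ccc(OCc2ccccc2)c(OCc2ccccc2)c1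
A3 | alternative 2 | (2S)-8-(benzyloxy)-2-[3,4-bis(benzyloxy)phenyl]-5-bromo-2,3-dihydro-4H-chromen-4-one | O=C1C[C@@H](c2ccc(OCc3ccccc3)c(OCc3ccccc3)c2)Oc2c(OCc3ccccc3)ccc(Br)c12
A4 | alternative 2 | methyl (2S,3S)-7-(benzyloxy)-2-[3,4-bis(benzyloxy)phenyl]-4-bromo-2,3-dihydro-1-benzofuran-3-carboxylate | COC(=O)[C@H]1c2c(Br)ccc(OCc3ccccc3)c2O[C@@H]1c1ccc(OCc2ccccc2)c(OCc2ccccc2)c1
A5 | alternative 3 | methyl (2R,3S)-3-[3,4-bis(benzyloxy)phenyl]-2-[3-({[tert-butyl(dimethyl)silyl]oxy}methyl)furan-2-yl]-3-(ethynyloxy)propanoate | COC(=O)[C@@H](c1occc1CO[Si](C)(C)C(C)(C)C)[C@H](OC#C)c1ccc(OCc2ccccc2)c(OCc2ccccc2)c1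
A6 | alternative 3 | methyl (2S,3S)-2-[3,4-bis(benzyloxy)phenyl]-4-({[tert-butyl(dimethyl)silyl]oxy}methyl)-7-hydroxy-2,3-dihydro-1-benzofuran-3-carboxylate | COC(=O)[C@H]1c2c(CO[Si](C)(C)C(C)(C)C)ccc(O)c2O[C@@H]1c1ccc(OCc2ccccc2)c(OCc2ccccc2)c1
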